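## Retrosynthetic overview

1. Target 14 ⇐ C6 carboxyl by hydroxycarbonylation of a C6 aryl triflate, and both acetates from a C8 phenol and a C20 alcohol; ring A therefore goes back to a symmetric 3,5-dioxygenated benzene ring, bought as 5-iodoresorcinol.
2. Ring B ⇐ one photoredox radical annulation: a C3 radical from a homobenzylic iodide adds to methyl acrylate (C2–C3), and the resulting C1 radical closes onto C8a (C1–C8a).
3. Enabling feature: C1 carries an oxidised carbon (C20), so C1=C2 can be an acrylate. In ring A the C6 carboxyl and the C8 oxygen are both meta to C4a, so both can descend from oxygen, and the two carbons ortho to C4a (C5 and C8a) are equivalent when the ring closes.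
4. Iodide ⇐ (S)-citronellal, which supplies C3, C4, C11 and the side chain, by enantioselective α-arylation with an aryl(mesityl)iodonium salt. C11 comes from the chiral pool, C4 from catalyst control, C1 from 1,4-induction in the ring closure.
5. Order of rings: ring A is bought; ring B is the only ring formed (step 5).

Key step: step 5

Assumption: all intermediates keep the atom numbering of the target tetralin (C1–C8a, C20 on C1, C11 the first side-chain carbon), and the (2R,5R) imidazolidinone is taken to direct Re-face arylation of the E-enamine as in its other enamine reactions (its antipode would be used if the sense proved opposite).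

## Route

Step 1
Reactants: 1 5-iodobenzene-1,3-diol
Product: 2 5-iodo-1,3-phenylene bis(2,2-dimethylpropanoate)
Conditions: PivCl (2.3 equiv), Et3N, DMAP (cat.), CH2Cl2, 0 °C to rt
Reagents that add atoms: pivaloyl chloride, CC(C)(C)C(=O)Cl
Why: DMAP-catalysed O-acylation of both phenols gives pivalates that should survive the oxidant, the borohydride and the radical step and fall off in the same hydride reduction that later reduces the C1 ester.

Step 2
Reactants: 2 5-iodo-1,3-phenylene bis(2,2-dimethylpropanoate)
Product: 3 [3,5-bis(pivaloyloxy)phenyl](2,4,6-trimethylphenyl)iodonium trifluoromethanesulfonate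
Conditions: mCPBA (1.1 equiv), mesitylene (1.1 equiv), TfOH (2 equiv), CH2Cl2, 0 °C to rt
Reagents that add atoms: mesitylene, Cc1cc(C)cc(C)c1; trifluoromethanesulfonic acid, OS(=O)(=O)C(F)(F)F
Why: One-pot diaryliodonium synthesis, in which the iodoarene is oxidised to a trivalent iodine species that substitutes mesitylene electrophilically; it tolerates electron-poor iodoarenes and installs mesityl as the non-transferred group.

Step 3
Reactants: 3 [3,5-bis(pivaloyloxy)phenyl](2,4,6-trimethylphenyl)iodonium trifluoromethanesulfonate; 4 (S)-citronellal (2 equiv)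
Product: 6 (2S,3S)-2-[3,5-bis(pivaloyloxy)phenyl]-3,7-dimethyloct-6-en-1-ol, via α-aryl aldehyde 5 (not isolated)
Conditions: CuBr (10 mol %), (2R,5R)-5-benzyl-2-tert-butyl-3-methylimidazolidin-4-one·Cl3CCO2H (10 mol %), NaHCO3, toluene/Et2O 2:1, 23 °C; then MeOH, NaBH4, 0 °C
Reagents that add atoms: none
Why: Enantioselective enamine α-arylation of an aldehyde with a diaryliodonium salt under CuBr/imidazolidinone dual catalysis should set C4 as S by catalyst-controlled arylation of the enamine face not shielded by the benzyl group, next to the untouched C11 centre of citronellal, and the immediate NaBH4 reduction prevents epimerisation of the α-aryl aldehyde.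

Step 4
Reactants: 6 (2S,3S)-2-[3,5-bis(pivaloyloxy)phenyl]-3,7-dimethyloct-6-en-1-ol
Product: 7 5-[(2S,3S)-1-iodo-3,7-dimethyloct-6-en-2-yl]-1,3-phenylene bis(2,2-dimethylpropanoate)
Conditions: I2, PPh3, imidazole, CH2Cl2, 0 °C to rt
Reagents that add atoms: iodine, II
Why: Appel-type iodination of the primary alcohol by SN2 displacement of the oxyphosphonium group touches neither stereocentre, and the electron-poor aryl ring disfavours phenonium participation.

Step 5
Reactants: 7 5-[(2S,3S)-1-iodo-3,7-dimethyloct-6-en-2-yl]-1,3-phenylene bis(2,2-dimethylpropanoate); 8 methyl acrylate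
Product: 9 methyl (1R,4S)-4-[(2S)-6-methylhept-5-en-2-yl]-6,8-bis(pivaloyloxy)-1,2,3,4-tetrahydronaphthalene-1-carboxylate
Conditions: fac-Ir(ppy)3 (2 mol %), K2HPO4 (2 equiv), 8 (3 equiv, added over 8 h), degassed MeCN (0.02 M), blue LEDs (450 nm), 25 °C
Reagents that add atoms: none
Why: Proposed new method: photoexcited Ir(ppy)3 transfers an electron to the C–I bond of 7 (dissociative reduction, as in photoredox Giese reactions of unactivated alkyl iodides) to give the primary C3 radical, which adds to the β-carbon of methyl acrylate (C2–C3 bond); the electrophilic α-ester radical at C1 then attacks arene carbon C8a, and the cyclohexadienyl radical is oxidised by tetravalent iridium and deprotonated by phosphate, so the cycle is redox-neutral. The closest known reaction types are the photoredox alkyl-radical addition/cyclisation of N-aryl acrylamides to oxindoles and the manganese triacetate-mediated annulation of benzylmalonates with alkenes to tetralins, of which this is the polarity-reversed variant. Ring B, the only ring formed, closes by a six-membered homolytic aromatic substitution (6-exo-trig if counted on the C8a=C8 bond). C1 is set in this closure: in the chair-like transition state the C4 side chain sits pseudoaxial to avoid the peri C5–H and the ester sits pseudoaxial to avoid the peri C8 pivalate, which places them on opposite faces (1,4-trans, 1R from 4S), and since addition of a stabilised radical to an arene is reversible the same diaxial preference should also hold under thermodynamic control. The step needs regioselectivity between the two carbons ortho to C4a, which is no issue because they are equivalent in the symmetric 3,5-bis(pivaloyloxy)phenyl ring, and chemoselectivity of the C3 radical for acrylate over 6-exo attack on the C14=C15 olefin and of the C1 radical for the arene over a second acrylate, which the slow addition of a modest excess of acrylate at high dilution is meant to secure.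

Step 6
Reactants: 9 methyl (1R,4S)-4-[(2S)-6-methylhept-5-en-2-yl]-6,8-bis(pivaloyloxy)-1,2,3,4-tetrahydronaphthalene-1-carboxylate
Product: 10 (1R,4S)-1-(hydroxymethyl)-4-[(2S)-6-methylhept-5-en-2-yl]-1,2,3,4-tetrahydronaphthalene-6,8-diol
Conditions: LiAlH4 (excess), THF, 0 °C to rt; Rochelle salt work-up
Reagents that add atoms: none
Why: Hydride reduction of all three esters should give the C20 primary alcohol from the C1 methyl ester faster than C1 can enolise, so C1 keeps its configuration, and cleaves both aryl pivalates to the phenols in the same operation.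

Step 7
Reactants: 10 (1R,4S)-1-(hydroxymethyl)-4-[(2S)-6-methylhept-5-en-2-yl]-1,2,3,4-tetrahydronaphthalene-6,8-diol
Product: 11 (1R,4S)-8-hydroxy-1-(hydroxymethyl)-4-[(2S)-6-methylhept-5-en-2-yl]-1,2,3,4-tetrahydronaphthalen-6-yl trifluoromethanesulfonate
Conditions: PhNTf2 (1.0 equiv), Et3N (1.2 equiv), CH2Cl2, −20 to 0 °C
Reagents that add atoms: N-phenylbis(trifluoromethanesulfonimide), O=S(=O)(N(c1ccccc1)S(=O)(=O)C(F)(F)F)C(F)(F)F
Why: Phenol triflation with N-phenyltriflimide leaves the primary alcohol alone, and with one equivalent at low temperature the C6 hydroxyl, flanked by two ring hydrogens, should react in preference to the C8 hydroxyl, which is shielded by the peri C1 hydroxymethyl group.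

Step 8
Reactants: 11 (1R,4S)-8-hydroxy-1-(hydroxymethyl)-4-[(2S)-6-methylhept-5-en-2-yl]-1,2,3,4-tetrahydronaphthalen-6-yl trifluoromethanesulfonate
Product: 12 [(1R,4S)-8-acetoxy-4-[(2S)-6-methylhept-5-en-2-yl]-6-(trifluoromethylsulfonyloxy)-1,2,3,4-tetrahydronaphthalen-1-yl]methyl acetate
Conditions: Ac2O (3 equiv), pyridine, DMAP (cat.), CH2Cl2, 0 °C to rt
Reagents that add atoms: acetic anhydride, CC(=O)OC(C)=O
Why: DMAP-catalysed acetylation of the remaining phenol and the primary alcohol installs both acetates of the target while the aryl triflate is inert.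

Step 9
Reactants: 12 [(1R,4S)-8-acetoxy-4-[(2S)-6-methylhept-5-en-2-yl]-6-(trifluoromethylsulfonyloxy)-1,2,3,4-tetrahydronaphthalen-1-yl]methyl acetate
Product: 14 (5R,8S)-4-acetoxy-5-(acetoxymethyl)-8-[(2S)-6-methylhept-5-en-2-yl]-5,6,7,8-tetrahydronaphthalene-2-carboxylic acid (CNP0223972.1), via mixed acetic anhydride 13 (not isolated)
Conditions: Pd(OAc)2 (5 mol %), dppf (10 mol %), CO (1 atm), KOAc (4 equiv), DMSO, 60 °C; then dilute aqueous acid work-up (pH 3)
Reagents that add atoms: carbon monoxide, [C-]#[O+]; potassium acetate, CC(=O)[O-].[K+]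
Why: Palladium-catalysed hydroxycarbonylation of an aryl triflate (oxidative addition of zerovalent palladium, CO insertion, capture of the acyl palladium by acetate, cleavage of the mixed anhydride at its acetyl carbonyl on work-up) runs in a medium free of hydroxide and alkoxide, so the aryl and alkyl acetates and the trisubstituted olefin should survive.

## Compound list

1 | 5-iodobenzene-1,3-diol (5-iodoresorcinol) | Oc1cc(O)cc(I)c1 | starting material
2 | 5-iodo-1,3-phenylene bis(2,2-dimethylpropanoate) | CC(C)(C)C(=O)Oc1cc(I)cc(OC(=O)C(C)(C)C)c1 | intermediate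
3 | [3,5-bis(pivaloyloxy)phenyl](2,4,6-trimethylphenyl)iodonium trifluoromethanesulfonate | CC(C)(C)C(=O)Oc1cc(OC(=O)C(C)(C)C)cc([I+]c2c(C)cc(C)cc2C)c1.[O-]S(=O)(=O)C(F)(F)F | intermediate
4 | (S)-citronellal, (3S)-3,7-dimethyloct-6-enal | O=CC[C@@H](C)CCC=C(C)C | starting material
5 | (2S,3S)-2-[3,5-bis(pivaloyloxy)phenyl]-3,7-dimethyloct-6-enal | O=C[C@@H]([C@@H](C)CCC=C(C)C)c1cc(OC(=O)C(C)(C)C)cc(OC(=O)C(C)(C)C)c1 | intermediate
6 | (2S,3S)-2-[3,5-bis(pivaloyloxy)phenyl]-3,7-dimethyloct-6-en-1-ol | OC[C@@H]([C@@H](C)CCC=C(C)C)c1cc(OC(=O)C(C)(C)C)cc(OC(=O)C(C)(C)C)c1 | intermediate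
7 | 5-[(2S,3S)-1-iodo-3,7-dimethyloct-6-en-2-yl]-1,3-phenylene bis(2,2-dimethylpropanoate) | IC[C@@H]([C@@H](C)CCC=C(C)C)c1cc(OC(=O)C(C)(C)C)cc(OC(=O)C(C)(C)C)c1 | intermediate
8 | methyl acrylate | C=CC(=O)OC | starting material
9 | methyl (1R,4S)-4-[(2S)-6-methylhept-5-en-2-yl]-6,8-bis(pivaloyloxy)-1,2,3,4-tetrahydronaphthalene-1-carboxylate | COC(=O)[C@@H]1CC[C@@H]([C@@H](C)CCC=C(C)C)c2cc(OC(=O)C(C)(C)C)cc(OC(=O)C(C)(C)C)c21 | intermediate
10 | (1R,4S)-1-(hydroxymethyl)-4-[(2S)-6-methylhept-5-en-2-yl]-1,2,3,4-tetrahydronaphthalene-6,8-diol | OC[C@@H]1CC[C@@H]([C@@H](C)CCC=C(C)C)c2cc(O)cc(O)c21 | intermediate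
11 | (1R,4S)-8-hydroxy-1-(hydroxymethyl)-4-[(2S)-6-methylhept-5-en-2-yl]-1,2,3,4-tetrahydronaphthalen-6-yl trifluoromethanesulfonate | OC[C@@H]1CC[C@@H]([C@@H](C)CCC=C(C)C)c2cc(OS(=O)(=O)C(F)(F)F)cc(O)c21 | intermediate
12 | [(1R,4S)-8-acetoxy-4-[(2S)-6-methylhept-5-en-2-yl]-6-(trifluoromethylsulfonyloxy)-1,2,3,4-tetrahydronaphthalen-1-yl]methyl acetate | CC(=O)OC[C@@H]1CC[C@@H]([C@@H](C)CCC=C(C)C)c2cc(OS(=O)(=O)C(F)(F)F)cc(OC(C)=O)c21 | intermediate
13 | acetic (1R,4S)-8-acetoxy-1-(acetoxymethyl)-4-[(2S)-6-methylhept-5-en-2-yl]-1,2,3,4-tetrahydronaphthalene-6-carboxylic anhydride | CC(=O)OC[C@@H]1CC[C@@H]([C@@H](C)CCC=C(C)C)c2cc(C(=O)OC(C)=O)cc(OC(C)=O)c21 | intermediate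
14 | (5R,8S)-4-acetoxy-5-(acetoxymethyl)-8-[(2S)-6-methylhept-5-en-2-yl]-5,6,7,8-tetrahydronaphthalene-2-carboxylic acid (1R,4S in target numbering) | CC(=O)OC[C@@H]1CC[C@@H]([C@@H](C)CCC=C(C)C)c2cc(C(=O)O)cc(OC(C)=O)c21 | target

## Summary

Total step count: 9. Longest linear sequence: 9 steps (1 to 14); 4 and 8 are bought and enter at steps 3 and 5.

Steps most likely to fail:

Step 5. The C1 radical may telomerise with further acrylate or be quenched before it closes onto the arene, and the ring closure may show incomplete facial selectivity. The fallback sets out from 7 and comes back at 9, separating the two bond formations with known reactions. A tin-free radical-chain Giese addition of 7 to 8 ((Me3Si)3SiH, AIBN, toluene, 80 °C), in which the silane reduces the C1 radical at once, should give methyl (5S,6S)-5-[3,5-bis(pivaloyloxy)phenyl]-6,10-dimethylundec-9-enoate F1. Enolate bromination (LDA, THF, −78 °C; then CBr4) should give methyl (5S,6S)-2-bromo-5-[3,5-bis(pivaloyloxy)phenyl]-6,10-dimethylundec-9-enoate F2 as a mixture at C2. Visible-light photoredox homolytic aromatic substitution of this α-bromo ester (fac-Ir(ppy)3, K2HPO4, MeCN, blue LEDs), with no acrylate present, should then close ring B to 9.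

Step 7. Triflation may spread to the C8 hydroxyl or to both phenols. The fallback sets out from 10 and comes back at 14. Exhaustive triflation (PhNTf2, 2.5 equiv, Et3N, CH2Cl2) should give (1R,4S)-1-(hydroxymethyl)-4-[(2S)-6-methylhept-5-en-2-yl]-1,2,3,4-tetrahydronaphthalene-6,8-diyl bis(trifluoromethanesulfonate) F3. Site-selective hydroxycarbonylation (Pd(OAc)2, dppf, CO, K2CO3, DMF/H2O, 70 °C), in which oxidative addition at the peri-shielded C8 triflate is much slower than at C6, should give (1R,4S)-1-(hydroxymethyl)-4-[(2S)-6-methylhept-5-en-2-yl]-8-(trifluoromethylsulfonyloxy)-1,2,3,4-tetrahydronaphthalene-6-carboxylic acid F4. Aqueous Et4NOH in dioxane at rt should cleave the remaining triflate to (1R,4S)-8-hydroxy-1-(hydroxymethyl)-4-[(2S)-6-methylhept-5-en-2-yl]-1,2,3,4-tetrahydronaphthalene-6-carboxylic acid F5. Ac2O/pyridine followed by aqueous work-up should acetylate both hydroxyls and give 14.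

Step 3. The β-branched enamine may be arylated slowly or with low facial selectivity, and the α-aryl aldehyde may epimerise. The fallback sets out from 2 and 4 and comes back at 6, giving up catalyst control for separation. Palladium-catalysed α-arylation of the aldehyde with aryl iodide 2 (Pd(OAc)2, rac-BINAP, Cs2CO3, dioxane, 80 °C) should give 5 together with its C4 epimer (2R,3S)-2-[3,5-bis(pivaloyloxy)phenyl]-3,7-dimethyloct-6-enal F6. Reduction of the mixture (NaBH4, MeOH, 0 °C) should give 6 and (2R,3S)-2-[3,5-bis(pivaloyloxy)phenyl]-3,7-dimethyloct-6-en-1-ol F7, from which 6 is separated by chromatography.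

Further compounds

F1 | step 5 | methyl (5S,6S)-5-[3,5-bis(pivaloyloxy)phenyl]-6,10-dimethylundec-9-enoate | COC(=O)CCC[C@@H]([C@@H](C)CCC=C(C)C)c1cc(OC(=O)C(C)(C)C)cc(OC(=O)C(C)(C)C)c1
F2 | step 5 | methyl (5S,6S)-2-bromo-5-[3,5-bis(pivaloyloxy)phenyl]-6,10-dimethylundec-9-enoate (mixture at C2) | COC(=O)C(Br)CC[C@@H]([C@@H](C)CCC=C(C)C)c1cc(OC(=O)C(C)(C)C)cc(OC(=O)C(C)(C)C)c1
F3 | step 7 | (1R,4S)-1-(hydroxymethyl)-4-[(2S)-6-methylhept-5-en-2-yl]-1,2,3,4-tetrahydronaphthalene-6,8-diyl bis(trifluoromethanesulfonate) | OC[C@@H]1CC[C@@H]([C@@H](C)CCC=C(C)C)c2cc(OS(=O)(=O)C(F)(F)F)cc(OS(=O)(=O)C(F)(F)F)c21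
F4 | step 7 | (1R,4S)-1-(hydroxymethyl)-4-[(2S)-6-methylhept-5-en-2-yl]-8-(trifluoromethylsulfonyloxy)-1,2,3,4-tetrahydronaphthalene-6-carboxylic acid | OC[C@@H]1CC[C@@H]([C@@H](C)CCC=C(C)C)c2cc(C(=O)O)cc(OS(=O)(=O)C(F)(F)F)c21
F5 | step 7 | (1R,4S)-8-hydroxy-1-(hydroxymethyl)-4-[(2S)-6-methylhept-5-en-2-yl]-1,2,3,4-tetrahydronaphthalene-6-carboxylic acid | OC[C@@H]1CC[C@@H]([C@@H](C)CCC=C(C)C)c2cc(C(=O)O)cc(O)c21
F6 | step 3 | (2R,3S)-2-[3,5-bis(pivaloyloxy)phenyl]-3,7-dimethyloct-6-enal | O=C[C@H]([C@@H](C)CCC=C(C)C)c1cc(OC(=O)C(C)(C)C)cc(OC(=O)C(C)(C)C)c1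
F7 | step 3 | (2R,3S)-2-[3,5-bis(pivaloyloxy)phenyl]-3,7-dimethyloct-6-en-1-ol | OC[C@H]([C@@H](C)CCC=C(C)C)c1cc(OC(=O)C(C)(C)C)cc(OC(=O)C(C)(C)C)c1
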